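## Assumptions

- Both phenols are carried as TBS ethers, and the C9 alcohol as a TES ether. Aldehyde **2** is commercial.
- The aryl group on C7 and C7' is 4-OTBS-3-methoxyphenyl (abbreviated Ar below).

## Retrosynthetic overview

1. The target comes from 5-exo cyclodehydration of triol **6**. The C9'–OH is activated and the C7–OH is the nucleophile, so the C7–O bond and the C7 stereocenter are never touched.
2. Triol **6** comes from LiAlH4 opening of lactone **5**. **5** is made by a trans-selective, anti-selective aldol of lactone **4** with aryl aldehyde **2**, which sets C8' and C7'.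
3. Lactone **4** comes from trans-5-aryl-4-formyl-γ-butyrolactone **3**, built by an organocatalytic aldol/lactonization of methyl 4-oxobutanoate (**1**) with **2**. The catalyst sets C7, and epimerization of the aldehyde α-carbon sets C8.
4. Ring order: the γ-lactone forms first (step 1). The THF forms last (step 5), after the lactone is reduced.

## Route

**Step 1**
- Reactants: **1** methyl 4-oxobutanoate; **2** 4-(tert-butyldimethylsilyloxy)-3-methoxybenzaldehyde.
- Product: **3** (4S,5S)-5-aryl-4-formyl-γ-butyrolactone (trans; 5-aryl = C7, 4-CHO = C8).
- Conditions: **2** (1 equiv), **1** (2 equiv, syringe-pump addition), D-proline (30 mol%), DMF, 4 °C, 24 h; then TsOH·H2O (10 mol%), PhMe, 50 °C, 2 h.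
- Reagents that add atoms: none (MeOH is lost on lactonization).
- Why: Proposed new method: a cross-aldol between an enolizable aldehyde donor and an electron-rich aryl aldehyde is normally poor because of donor self-aldol and a weak electrophile. Here the enamine adds to the Re/Si face of the aryl aldehyde under proline carboxylic-acid direction. The D-enantiomer gives the (S)-carbinol, as L-proline gives (R) in the acetone–aryl-aldehyde aldol. The γ-hydroxy ester then lactonizes irreversibly. The aldehyde α-carbon epimerizes through the enamine/enol until the thermodynamically favoured 4,5-trans lactone is trapped. The closest known reaction types are the proline-catalyzed cross-aldol of aldehydes and aldol/lactonization to paraconic lactones.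

**Step 2**
- Reactants: **3**; Et3SiH.
- Product: **4** (4R,5S)-4-(triethylsilyloxymethyl)-5-aryl-γ-butyrolactone.
- Conditions: Et3SiH (1.1 equiv), B(C6F5)3 (2 mol%), CH2Cl2, 0 °C, 30 min.
- Reagents that add atoms: triethylsilane, CC[SiH](CC)CC.
- Why: B(C6F5)3-catalyzed hydrosilylation reduces the aldehyde faster than the lactone and gives the protected primary alcohol in one step. No stereocenter is touched.

**Step 3**
- Reactants: **4**; **2**.
- Product: **5** lactone aldol adduct, with the new side chain at C8' trans to the C8 substituent and the C7' carbinol anti.
- Conditions: LiHMDS (1.1 equiv), THF, −78 °C, 30 min; then **2** (1.3 equiv), −78 °C, 1 h; sat. NH4Cl.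
- Reagents that add atoms: none.
- Why: This is a lactone-enolate aldol. The electrophile approaches the enolate face anti to the adjacent C8 CH2OTES group, which sets C8'. The constrained (E)-lactone enolate reacts through a Zimmerman–Traxler chair to give the anti aldol, which sets C7' (minor syn epimer removed by chromatography).

**Step 4**
- Reactants: **5**; LiAlH4.
- Product: **6** acyclic triol, HOCH2–CH(CH(OH)Ar)–CH(CH2OTES)–CH(OH)Ar.
- Conditions: LiAlH4 (2 equiv), THF, 0 °C, 30 min; Rochelle salt work-up.
- Reagents that add atoms: none (hydride adds only H).
- Why: Lactone reduction to the diol opens the ring at the acyl C–O bond, so all four stereocenters are untouched. The only free primary alcohol left is C9'–OH, because C9 is silyl-protected.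

**Step 5**
- Reactants: **6**.
- Product: **7** bis-TBS, TES-protected 2,3,4-trisubstituted THF.
- Conditions: Bu3P=CHCN (CMBP, 2 equiv), PhMe, 90 °C, 12 h.
- Reagents that add atoms: none (CMBP leaves as Bu3P=O and MeCN).
- Why: This is a Mitsunobu-type (Tsunoda) cyclodehydration. The primary C9'–OH is activated and the C7–OH closes the ring by 5-exo-tet attack. The C7'–OH would need a 4-membered ring and cannot compete, and C7 keeps its configuration because its C–O bond is retained.

**Step 6**
- Reactants: **7**.
- Product: **8** target.
- Conditions: TBAF (4 equiv), AcOH (4 equiv), THF, 0 °C to rt, 3 h.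
- Reagents that add atoms: none.
- Why: Buffered fluoride removes the TES ether and both aryl TBS ethers. The AcOH keeps the medium from becoming basic, which prevents quinone-methide formation from the p-hydroxybenzylic centers.

## Compound list

| # | Name | SMILES | Role |
|---|---|---|---|
| 1 | methyl 4-oxobutanoate | COC(=O)CCC=O | starting material |
| 2 | 4-(TBSO)-3-methoxybenzaldehyde | COc1cc(C=O)ccc1O[Si](C)(C)C(C)(C)C | starting material |
| 3 | trans-5-aryl-4-formyl-γ-butyrolactone | O=C1C[C@H](C=O)[C@@H](c2ccc(O[Si](C)(C)C(C)(C)C)c(OC)c2)O1 | intermediate |
| 4 | 4-(TESOCH2)-5-aryl-γ-butyrolactone | O=C1C[C@H](CO[Si](CC)(CC)CC)[C@@H](c2ccc(O[Si](C)(C)C(C)(C)C)c(OC)c2)O1 | intermediate |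
| 5 | lactone aldol adduct | O=C1[C@@H]([C@H](O)c2ccc(O[Si](C)(C)C(C)(C)C)c(OC)c2)[C@H](CO[Si](CC)(CC)CC)[C@@H](c2ccc(O[Si](C)(C)C(C)(C)C)c(OC)c2)O1 | intermediate |
| 6 | acyclic triol (C9-OTES) | OC[C@@H]([C@H](O)c1ccc(O[Si](C)(C)C(C)(C)C)c(OC)c1)[C@H](CO[Si](CC)(CC)CC)[C@H](O)c1ccc(O[Si](C)(C)C(C)(C)C)c(OC)c1 | intermediate |
| 7 | protected THF | COc1cc([C@@H](O)[C@@H]2CO[C@H](c3ccc(O[Si](C)(C)C(C)(C)C)c(OC)c3)[C@H]2CO[Si](CC)(CC)CC)ccc1O[Si](C)(C)C(C)(C)C | intermediate |
| 8 | target (C20H24O7) | COc1cc([C@@H](O)[C@@H]2CO[C@H](c3ccc(O)c(OC)c3)[C@H]2CO)ccc1O | target |

## Totals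

- Total steps: 6.
- Longest linear sequence: 6.

## Three steps most likely to fail

1. **Step 1 (proposed new step).** Donor self-aldol, a sluggish electron-rich aryl aldehyde, or a poor trans/cis lactone ratio could give low yield or selectivity.
   - Fallback (known chemistry): an Evans syn-aldol of the N-[3-(methoxycarbonyl)propanoyl] oxazolidinone with **2**, using the auxiliary enantiomer that gives the (S)-carbinol. Lactonization of the syn aldol gives the trans lactone. LiOOH cleavage and BH3·SMe2 reduction of the resulting acid give the hydroxymethyl lactone, which is silylated to **4**.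
2. **Step 3.** The anti:syn ratio at C7' may be modest, and retro-aldol can erode it.
   - Fallback: acylate the lactone enolate with methyl 4-OTBS-3-methoxybenzoate to give the trans α-aroyl lactone. Reduce the ketone with CBS/BH3 after LiAlH4 opening, using the CBS enantiomer that gives the configuration drawn in **6**, so C7' is set by a catalyst rather than by the aldol.
3. **Step 5.** The electron-rich benzylic alcohols could be activated or ionized, or the cyclization could be unselective.
   - Fallback: change the ring-forming logic. Protect C7'–OH in **5** as its TES ether, reduce the lactone with DIBAL-H to the lactol, and reduce the lactol with Et3SiH/BF3·OEt2. The THF then closes through the pre-existing C7–O bond with no alcohol activation.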